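## Analysis of the target

- **Ring system.** The target is a heptacycle of formula C30H28N2O4. It is built from two 4-oxygenated 1-methylquinolin-2-one units: Q1 (rings A and B) and Q2 (rings F and G). They are joined through a ten-carbon core whose seven skeletal carbons are labelled C-a to C-g: C-a is the CMe2 carbon, C-b the adjacent CH, C-c and C-d the alkene carbons, C-e the quaternary C(Me)(O), C-f the CH2, and C-g the CH bound to C-3 of Q2.
- **Rings of the core.** Ring C is a dihydropyran (O, C-a, C-b, C-c plus C-3/C-4 of Q1). Ring D is a cyclohexene (C-b, C-c=C-d, C-e, C-f, C-g). Ring E is a dihydropyran (O, C-e, C-f, C-g plus C-3/C-4 of Q2). Rings D and E share C-e, C-f and C-g, so together they form a 2-oxabicyclo[3.3.1]nonene.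
- **The feature the route exploits.** C-g and C-e sit 1,3 to each other on ring E, exactly as C-4 and C-2 of a pyran fused to Q2. They are bridged by the three-carbon allyl unit C-b–C-c=C-d, which is the C-3/C-4/4-methyl unit of a pyran fused to Q1. C-e is fully substituted (Me, O, C-d, C-f).
- **Stereocentres.** From the SMILES they are C-b (S), C-e (S) and C-g (R). C-e and C-g are bridgeheads and fix each other. C-b is the only independent centre: its hydrogen lies on the face of ring D that carries the ring E bridge, and C-a lies on the open (exo) face.
- **Oxidation level.** The molecule equals two pyranoquinolinone monomers minus H2, and the two halves are not equivalent. A plain dimerisation therefore cannot give it without a later oxidation.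
- **Sensitive groups.** The tertiary allylic ether at C-e and the tertiary ether at C-a can ionise in strong acid. The alkene C-c=C-d, conjugated with Q1, can migrate to C-b=C-c, which would erase C-b. The two N-methyl lactams are robust and no protecting group is needed.
- **What makes it hard.** Two C–C bonds join the halves, one of them to a quaternary carbon. The ring is bridged. The absolute configuration must be set in a molecule with no handle for an auxiliary or a classical resolution.

## Retrosynthetic reasoning

**Cut 1: C-d–C-e and C-b–C-g of 12.** These are the only two C–C bonds between the halves, and they end at the two positions of ring E that are 1,3 to each other. Cutting both turns ring E into the flat, achiral pyrylium ion 10 (electrophilic at C-4 = C-g and C-2 = C-e) and turns the bridge into the allyl unit of the 4-methylchromene 6 (nucleophilic at C-b, and at C-d after proton loss). The sum 6 + 10 minus one proton has exactly the composition of 12, so no redox step is needed. The forward reaction is a [3+3] bicycloannulation that must form both bonds, close ring D, and set C-g, C-e and C-b. The two partners are tricyclic, of equal size and without a lasting stereocentre. Cutting elsewhere (for example at the C–O bonds) would leave the two hindered C–C bonds for separate steps.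

**Cut 2: the first of the two bonds, C-b–C-g (11 to 6 + 10).** Within the key step the less hindered electrophilic site (C-g, a CH) is paired with the more hindered nucleophilic site (C-b, next to CMe2). The quaternary centre C-e is left for the intramolecular second bond, where the tether enforces both the ring size and the face.

**Cut 3: the pyrylium ion 10 back to ketal 9, and 9 to 1 and 7.** Ketal 9 stores the pyrylium ion in neutral, isolable form. Its racemic ketal centre is irrelevant because ionisation removes it. The bonds cut are C-3 of Q2 to C-g and O to C-e, a condensation of the 1,3-dicarbonyl-like quinolinone 1 with the masked β-keto aldehyde 7, passing through enone 8.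

**Cut 4: chromene 6 back to ketone 4 (C-c–C-d, then dehydration via 5), and 4 to 1 and 2.** The 4-methyl group is added as a methyl nucleophile to the ketone. Ketone 4 arises by acylation at C-3 of 1 (bond C-3 to C-c, intermediate 3) and oxa-Michael closure (O to C-a). Both halves therefore come from the same commercial quinolinone 1.

## Alternatives that were turned down

**Alternative 1:** the textbook, biomimetic route.
- Disconnection: C-b–C-g and C-c–C-d as the two bonds of a [4+2] cycloaddition, with the C-c=C-d unsaturation and the O–C-e bond removed first. This leads to the monomer 2,2,6-trimethylpyranoquinolinone A1 and its ring-opened dienol tautomer A2.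
- Forward key step: thermal Diels–Alder reaction of A2 (diene C-g=C-f–C-e=C-d) with the pyran alkene of A1, acid-induced addition of the phenolic OH to C-e to give the saturated dimer A3, then dehydrogenation of C-c–H/C-d–H with a quinone oxidant.
- Why turned down: the cycloaddition is uncatalysed and needs high temperature, so neither endo/exo selectivity nor orientation is controlled, and A2 also adds to itself. It is racemic and offers no place for a chiral catalyst. It creates a stereocentre at C-c that the oxidation must then destroy. The late oxidation has to pick C-c–H and then lose a proton from C-d rather than C-b. The route ends in a resolution of a mixture of isomers.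

**Alternative 2:** tethered cycloisomerisation.
- Disconnection: only C-b–C-g, giving the bis-chromene A5, an isomer of 12 in which C-d already links C-c and C-e. A5 would come from enal A4 and 1 by Knoevenagel condensation and oxa-6π electrocyclisation.
- Forward key step: protonation of the Q2 chromene at C-f, attack of C-b on the C-g cation, and proton loss from C-d.
- Why turned down: A4 needs four to five linear steps from 4 (allylation, dehydration, oxidation to the enal), all for a key step that forms one C–C bond. The only stereocentre of A5 (C-e) is labile through electrocyclic ring opening, so no chirality can be stored. The ring-opened form of A5 can also close by a hetero-Diels–Alder mode (O of Q2 onto C-c) to a constitutional isomer. The route is linear where the chosen one is convergent.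

**Alternative 3:** chiral-pool "terpene" route.
- Disconnection: Q2 removed from C-g and C-e, and ring D traced to a p-menthane. The tricycle A6 (rings B, C, D) would come from 1 and an enantiopure p-mentha-2,8-dien-1-ol by Friedel–Crafts allylation and hydroalkoxylation.
- Forward key steps: shift of the alkene in A6 to C-e=C-f, allylic oxidation at C-g, ionisation and capture by 1 at C-g trans to C-a, hydroalkoxylation at C-e, and a final dehydrogenation across C-c/C-d.
- Why turned down: the terpene supplies only C-b, and its second stereocentre (C-c) ends as sp2. Three isomerisation or redox adjustments are needed on a skeleton with three competing allylic sites (C-g, C-c, the methyl group). The allyl cation can be captured at either terminus and on either face. At least seven steps would be required.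

Key step: step 4

## Route

Assumption: the sense of induction of the chiral acid in step 4 cannot be predicted with confidence; the catalyst enantiomer is not assigned in advance, and a first run is to show which one favours 12.

Step 1
Reactants: 1 4-hydroxy-1-methylquinolin-2(1H)-one; 2 3-methylbut-2-enoic acid
Product: 4 2,2,6-trimethyl-2,3-dihydro-4H-pyrano[3,2-c]quinoline-4,5(6H)-dione, via acyl enone 3 (not isolated)
Conditions: P2O5/MeSO3H (Eaton's reagent), 70 °C
Reagents that add atoms: none
Why: Friedel–Crafts-type C-3 acylation of the 4-hydroxyquinolinone by the activated acid gives enone 3, whose 4-OH then adds to the β,β-dimethyl enone in an acid-catalysed oxa-Michael closure (chroman-4-one synthesis); only the 4-oxygen can close, so the angular [3,2-c] ring is the sole outcome.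

Step 2
Reactants: 4 2,2,6-trimethyl-2,3-dihydro-4H-pyrano[3,2-c]quinoline-4,5(6H)-dione
Product: 6 2,2,4,6-tetramethyl-2H-pyrano[3,2-c]quinolin-5(6H)-one, via tertiary alcohol 5 (not isolated)
Conditions: MeMgBr, CeCl3, THF, −78 to 0 °C; aq NH4Cl; then TsOH·H2O (5 mol %), toluene, 80 °C
Reagents that add atoms: methylmagnesium bromide, C[Mg]Br
Why: The organocerium reagent formed from MeMgBr and CeCl3 should add 1,2 to the ketone with little enolisation while the N-methyl lactam stays untouched at low temperature; acid-catalysed E1 dehydration of 5 through the oxygen-stabilised C-c cation should give the conjugated endocyclic chromene (Grignard addition–dehydration), and no stereocentre remains.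

Step 3
Reactants: 1 4-hydroxy-1-methylquinolin-2(1H)-one; 7 4,4-dimethoxybutan-2-one
Product: 9 2-methoxy-2,6-dimethyl-2H-pyrano[3,2-c]quinolin-5(6H)-one (racemic), via open enone 8 (not isolated)
Conditions: 7 (2 equiv), PPTS (10 mol %), MeOH, 3 Å MS, 55 °C
Reagents that add atoms: methanol, CO
Why: Under mild acid 7 loses methanol to the β-methoxy enone, which C-3 of 1 attacks in a vinylogous addition–elimination to give 8; keto–enol tautomerism allows E/Z exchange, the 4-OH closes onto the ketone and methanol traps the hemiketal as the cyclic mixed ketal (2-alkoxy-2H-pyran formation from a cyclic 1,3-dicarbonyl and a β-keto acetal). The ketal centre is racemic and is erased in step 4.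

Step 4
Reactants: 6 2,2,4,6-tetramethyl-2H-pyrano[3,2-c]quinolin-5(6H)-one; 9 2-methoxy-2,6-dimethyl-2H-pyrano[3,2-c]quinolin-5(6H)-one (racemic)
Product: 12 the target heptacycle with C-b (S) and C-e (S) and C-g (R), via pyrylium ion 10 (not isolated), via C-4 adduct 11 (not isolated)
Conditions: 3,3′-bis(2,4,6-triisopropylphenyl)-1,1′-binaphthyl-2,2′-diyl N-triflylphosphoramide (10 mol %, enantiomer chosen for the configuration of 12), 5 Å MS, toluene, −20 °C to rt; 9 added slowly to 6 (1.5 equiv)
Reagents that add atoms: none
Why: Proposed new method: the chiral acid ionises ketal 9 to the flat pyrylium ion 10, held as a contact ion pair with the chiral phosphoramidate, so the racemic ketal centre is erased and the step is enantioconvergent; the closest known reaction type is the chiral-phosphoric-acid-catalysed formal [3+3] annulation of 1-benzopyrylium ions generated in situ with C,O-bis-nucleophiles (2-naphthols, cyclic 1,3-diones) to 2,8-dioxabicyclo[3.3.1]nonanes, extended here to a C,C-bis-nucleophile, the allyl unit C-b/C-c/C-d of 6. C-b, the only nucleophilic terminus of the endocyclic chromene, attacks C-4 of 10 (C-g) rather than the methyl-bearing C-2, and loss of a proton from the C-d methyl group of the resulting oxygen-stabilised C-c cation gives 11, which carries an exocyclic methylene and a 4H-pyran enol ether. Protonation of that enol ether at C-f gives the oxocarbenium ion at C-e, which the C-d terminus of the 1,1-disubstituted alkene captures in a Prins closure; this forms the six-membered ring D (endo with respect to the alkene, exo with respect to the C=O+ bond) and thereby bridges ring E into the 2-oxabicyclo[3.3.1]nonene, and proton loss from C-d restores conjugation as C-c=C-d. C-g is set in the first C–C bond formation by the face of 10 that the chiral anion leaves open. C-e follows from C-g, because the three-atom tether can reach C-e only on the face of ring E that carries the C-g substituent (1,3-diaxial bridging). C-b is expected to be under thermodynamic control: its epimer and the C-b=C-c alkene isomer return to the common C-c cation by reversible protonation, and the isomer with C-a on the exo face of ring D, away from Q2 and free of allylic strain between the C-a methyl groups and the C-g substituent, should be the resting point. The selectivities needed are C-4 over C-2 attack on the pyrylium ion, C-b over C-d as the first nucleophilic site (secured by using the isolated endocyclic isomer 6 and an acid too weak to isomerise it quickly), and cross- over self-condensation of 10 through its acidic 2-methyl group (secured by the low, catalytic concentration of 10 and slow addition of 9 to excess 6).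

## Compound list

1 | 4-hydroxy-1-methylquinolin-2(1H)-one | Cn1c(=O)cc(O)c2ccccc21 | starting material
2 | 3-methylbut-2-enoic acid | CC(C)=CC(=O)O | starting material
3 | 4-hydroxy-1-methyl-3-(3-methylbut-2-enoyl)quinolin-2(1H)-one | CC(C)=CC(=O)c1c(O)c2ccccc2n(C)c1=O | intermediate (not isolated)
4 | 2,2,6-trimethyl-2,3-dihydro-4H-pyrano[3,2-c]quinoline-4,5(6H)-dione | Cn1c(=O)c2c(c3ccccc31)OC(C)(C)CC2=O | intermediate
5 | 4-hydroxy-2,2,4,6-tetramethyl-3,4-dihydro-2H-pyrano[3,2-c]quinolin-5(6H)-one (racemic) | Cn1c(=O)c2c(c3ccccc31)OC(C)(C)CC2(C)O | intermediate (not isolated)
6 | 2,2,4,6-tetramethyl-2H-pyrano[3,2-c]quinolin-5(6H)-one | Cn1c(=O)c2c(c3ccccc31)OC(C)(C)C=C2C | intermediate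
7 | 4,4-dimethoxybutan-2-one | CC(=O)CC(OC)OC | starting material
8 | 4-hydroxy-1-methyl-3-[(1E)-3-oxobut-1-en-1-yl]quinolin-2(1H)-one | CC(=O)/C=C/c1c(O)c2ccccc2n(C)c1=O | intermediate (not isolated)
9 | 2-methoxy-2,6-dimethyl-2H-pyrano[3,2-c]quinolin-5(6H)-one (racemic) | Cn1c(=O)c2c(c3ccccc31)OC(C)(OC)C=C2 | intermediate
10 | 2,6-dimethyl-5-oxo-5,6-dihydropyrano[3,2-c]quinolin-1-ium (ion pair with the chiral phosphoramidate) | CN1C(=O)C2=C(C3=CC=CC=C13)[O+]=C(C)C=C2 | intermediate (not isolated)
11 | 3-(2,6-dimethyl-5-oxo-5,6-dihydro-4H-pyrano[3,2-c]quinolin-4-yl)-2,2,6-trimethyl-4-methylidene-3,4-dihydro-2H-pyrano[3,2-c]quinolin-5(6H)-one, C-b and C-g configured as in 12 | Cn1c(=O)c2c(c3ccccc31)OC(C)(C)[C@H](C2=C)[C@H]2C=C(C)Oc3c2c(=O)n(C)c2ccccc32 | intermediate (not isolated)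
12 | CNP0104925.2: heptacycle in which the Q1-fused 2,2-dimethyldihydropyran (ring C) and the Q2-fused 2-methyldihydropyran (ring E) are joined through cyclohexene ring D; C-b (S), C-e (S), C-g (R); H on C-b on the face of ring D that carries the ring E bridge | Cn1c(=O)c2c(c3ccccc31)OC(C)(C)[C@@H]1C2=C[C@]2(C)C[C@H]1c1c(c3ccccc3n(C)c1=O)O2 | target

## Step count and risk

Total step count: 4. Longest linear sequence: 3 steps (1 to 4 to 6 to 12); the branch from 1 to 9 is one step.

**Step 4 (key step, proposed new method).**
- What may go wrong:
  - Weak facial discrimination at C-g, because the nucleophile has no hydrogen-bond donor to anchor it to the chiral anion.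
  - Acid-induced isomerisation of 6 to its exocyclic tautomer, so that the first bond forms from C-d to C-g and the sequence stalls before the crowded alternative closure.
  - Self-condensation of the pyrylium ion through its 2-methyl group.
- Fallback (regiospecific, stepwise, known reaction types). It sets out from 4, uses 9, and comes back to the route at 11 and then 12.
  - O-Triflation of 4 (Tf2O, 2,6-di-tert-butyl-4-methylpyridine, CH2Cl2) gives 2,2,6-trimethyl-5-oxo-5,6-dihydro-2H-pyrano[3,2-c]quinolin-4-yl trifluoromethanesulfonate F1.
  - Kumada coupling of F1 with Me3SiCH2MgCl and Pd(PPh3)4 gives the allylsilane 2,2,6-trimethyl-4-[(trimethylsilyl)methyl]-2H-pyrano[3,2-c]quinolin-5(6H)-one F2.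
  - Hosomi–Sakurai reaction of F2 with 9 (TMSOTf, CH2Cl2, −78 °C) can only bond through C-b (γ-attack with loss of silicon) and gives the exocyclic methylene directly. It should deliver 11 as the racemate, that is 11 together with its enantiomer, the (C-b, C-g)-antipode of the C-4 adduct F3.
  - An achiral sulfonic acid then effects the Prins closure to racemic 12, that is 12 together with its enantiomer, the (C-b R, C-e R, C-g S)-heptacycle F4.
  - 12 is separated by preparative supercritical-fluid chromatography on a polysaccharide chiral stationary phase.

**Step 3.**
- What may go wrong: ionisation of the product ketal under the conditions of its own formation, followed by capture of the pyrylium ion by a second molecule of 1 (C-3 first, then O), which would consume material as a bridged two-to-one adduct. The excess of 7 and the methanol solvent are meant to suppress this.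
- Fallback (builds the enone by olefination instead of vinylogous substitution). It sets out from 1 and returns at 8 and then 9.
  - C-3 formylation of 1 (Reimer–Tiemann conditions, CHCl3/aq NaOH) gives 4-hydroxy-1-methyl-2-oxo-1,2-dihydroquinoline-3-carbaldehyde F5.
  - Wittig olefination of F5 with 1-(triphenylphosphoranylidene)propan-2-one gives enone 8, here isolated.
  - Ketalisation of 8 (PPTS, MeOH, 3 Å MS) gives 9.

**Step 1.**
- What may go wrong: alkylation before acylation. C-3 of 1 may capture the tertiary cation of protonated 2 and then lactonise, giving the isomeric 4,4-dimethyl lactone in place of the chromanone.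
- Fallback (fixes the acyl carbon first and brings in C-a as acetone). It sets out from 1 and returns at 4.
  - C-Acetylation of 1 (acetic acid in polyphosphoric acid, 110 °C) gives 3-acetyl-4-hydroxy-1-methylquinolin-2(1H)-one F6.
  - Kabbe condensation of F6 with acetone and pyrrolidine (enamine aldol, dehydration, oxa-Michael closure) gives 4.

**Step 2.**
- What may go wrong: enolisation of 4 by the basic organometallic followed by β-elimination of the aryloxide (retro-oxa-Michael ring opening), or competing attack on the vinylogous ester carbon of the quinolinone.
- Fallback (non-basic olefination in place of carbonyl addition). It sets out from 4 and returns at 6.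
  - Methylenation of 4 with the Petasis reagent Cp2TiMe2 (toluene, 70 °C) gives 2,2,6-trimethyl-4-methylidene-3,4-dihydro-2H-pyrano[3,2-c]quinolin-5(6H)-one F7.
  - Acid-catalysed migration of the exocyclic alkene of F7 into the ring (TsOH, toluene) gives 6.

## Further compounds

F1 | step 4 | 2,2,6-trimethyl-5-oxo-5,6-dihydro-2H-pyrano[3,2-c]quinolin-4-yl trifluoromethanesulfonate | Cn1c(=O)c2c(c3ccccc31)OC(C)(C)C=C2OS(=O)(=O)C(F)(F)F
F2 | step 4 | 2,2,6-trimethyl-4-[(trimethylsilyl)methyl]-2H-pyrano[3,2-c]quinolin-5(6H)-one | Cn1c(=O)c2c(c3ccccc31)OC(C)(C)C=C2C[Si](C)(C)C
F3 | step 4 | enantiomer of C-4 adduct 11 | Cn1c(=O)c2c(c3ccccc31)OC(C)(C)[C@@H](C2=C)[C@@H]2C=C(C)Oc3c2c(=O)n(C)c2ccccc32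
F4 | step 4 | enantiomer of 12, (C-b R, C-e R, C-g S)-heptacycle | Cn1c(=O)c2c(c3ccccc31)OC(C)(C)[C@H]1C2=C[C@@]2(C)C[C@@H]1c1c(c3ccccc3n(C)c1=O)O2
F5 | step 3 | 4-hydroxy-1-methyl-2-oxo-1,2-dihydroquinoline-3-carbaldehyde | Cn1c(=O)c(C=O)c(O)c2ccccc21
F6 | step 1 | 3-acetyl-4-hydroxy-1-methylquinolin-2(1H)-one | CC(=O)c1c(O)c2ccccc2n(C)c1=O
F7 | step 2 | 2,2,6-trimethyl-4-methylidene-3,4-dihydro-2H-pyrano[3,2-c]quinolin-5(6H)-one | Cn1c(=O)c2c(c3ccccc31)OC(C)(C)CC2=C
A1 | alternative 1 | 2,2,6-trimethyl-2H-pyrano[3,2-c]quinolin-5(6H)-one | Cn1c(=O)c2c(c3ccccc31)OC(C)(C)C=C2
A2 | alternative 1 | 4-hydroxy-1-methyl-3-[(1E)-3-methylbuta-1,3-dien-1-yl]quinolin-2(1H)-one | C=C(C)/C=C/c1c(O)c2ccccc2n(C)c1=O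
A3 | alternative 1 | saturated dimer (C-c–H, C-d H2), rings C and D cis-fused, racemic, one enantiomer drawn | Cn1c(=O)c2c(c3ccccc31)OC(C)(C)[C@@H]1[C@H]2C[C@]2(C)C[C@H]1c1c(c3ccccc3n(C)c1=O)O2
A4 | alternative 2 | (2E)-3-methyl-4-(2,2,6-trimethyl-5-oxo-5,6-dihydro-2H-pyrano[3,2-c]quinolin-4-yl)but-2-enal | Cn1c(=O)c2c(c3ccccc31)OC(C)(C)C=C2C/C(C)=C/C=O
A5 | alternative 2 | 4-[(2,6-dimethyl-5-oxo-5,6-dihydro-2H-pyrano[3,2-c]quinolin-2-yl)methyl]-2,2,6-trimethyl-2H-pyrano[3,2-c]quinolin-5(6H)-one (racemic) | Cn1c(=O)c2c(c3ccccc31)OC(C)(C)C=C2CC1(C)C=Cc2c(O1)c1ccccc1n(C)c2=O
A6 | alternative 3 | trans-fused tricycle of rings B, C and D with the alkene at C-d=C-e and C-b configured as in 12 | Cn1c(=O)c2c(c3ccccc31)OC(C)(C)[C@H]1CCC(C)=C[C@H]21
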